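**Retrosynthetic overview**
1. Target 17 ⇐ desilylation and acetylation at the side-chain carbinol C1' of diol 15 ⇐ a single syn-dihydroxylation of the exocyclic C5=C1' alkene of dienone 14, anti to the C4 silyloxy group, which sets C5 and C1' together.
2. Dienone 14 ⇐ closure of the only ring by forming the C1(=O)–C2 bond: rhodium-catalysed intramolecular trans hydroacylation of the acyclic ynal 13.
3. Ynal 13 ⇐ enal 8 + ethynyltrimethylsilane by catalytic enantioselective alkynylation (the one stereocentre set by catalysis, later C4); 8 ⇐ alkenyl bromide 6 ⇐ 1-hexadecene + crotonaldehyde.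
4. Enabling feature: ring atoms C1 (C=O) and C2 (=CH) are an acyl carbon and the terminal carbon of a former C≡C unit, held 1,4 through C5 and C4. The cis C2=C3 ring alkene is what trans addition of acyl and H across that alkyne gives, and C5 is fully substituted (alkylidene, later the tertiary carbinol), so the formyl group cannot enolize.
5. Ring order: one carbocycle only, formed in step 9; no temporary ring or tether.

Key step: step 9

Remark on the chemistry: the facial sense of the zinc–ProPhenol alkynylation on enal 8 is assigned by analogy, so the ligand antipode is exchanged if the opposite carbinol forms; 1-hexadecene, crotonaldehyde and ethynyltrimethylsilane are taken as commercial.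

**Step 1**
Reactants: 1 1-hexadecene; 2 (E)-but-2-enal (crotonaldehyde)
Product: 3 (E)-heptadec-2-enal
Conditions: second-generation Hoveyda–Grubbs catalyst (2 mol%), 2 (4 equiv), CH2Cl2, 40 °C
Reagents that add atoms: none
Why: Olefin cross-metathesis of a terminal alkene with excess crotonaldehyde should give the conjugated enal with the thermodynamic E geometry; no stereocentre is involved.

**Step 2**
Reactants: 3 (E)-heptadec-2-enal
Product: 5 (Z)-2-bromoheptadec-2-enal, via dibromoaldehyde 4 (not isolated)
Conditions: Br2 (1.05 equiv), CH2Cl2, −20 °C; then Et3N (1.5 equiv), 0 °C to rt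
Reagents that add atoms: bromine, BrBr
Why: Bromine addition followed by amine-induced dehydrobromination (loss of the acidic alpha proton and the beta bromide) is the standard alpha-bromination of enals and should give the (Z)-2-bromoenal, with the alkyl chain cis to Br.

**Step 3**
Reactants: 5 (Z)-2-bromoheptadec-2-enal
Product: 6 (Z)-2-bromo-1,1-dimethoxyheptadec-2-ene
Conditions: HC(OMe)3 (3 equiv), p-TsOH·H2O (2 mol%), MeOH, rt
Reagents that add atoms: trimethyl orthoformate, COC(OC)OC; methanol, CO
Why: Acid-catalysed acetalization with orthoformate as water scavenger masks the aldehyde for the halogen–lithium exchange and leaves the alkene geometry untouched.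

**Step 4**
Reactants: 6 (Z)-2-bromo-1,1-dimethoxyheptadec-2-ene
Product: 8 (E)-2-(dimethoxymethyl)heptadec-2-enal, via alkenyllithium 7 (not isolated)
Conditions: t-BuLi (2.1 equiv), Et2O, −78 °C; then DMF, −78 to 0 °C; H2O
Reagents that add atoms: N,N-dimethylformamide, CN(C)C=O
Why: Bromine–lithium exchange on an alkenyl bromide goes with retention and the alkenyllithium is configurationally stable at −78 °C, so formylation places the new CHO cis to the tetradecyl chain, which fixes the later E alkylidene geometry (alkyl cis to the carbinol carbon).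

**Step 5**
Reactants: 8 (E)-2-(dimethoxymethyl)heptadec-2-enal; 9 ethynyltrimethylsilane
Product: 10 (3S,4E)-4-(dimethoxymethyl)-1-(trimethylsilyl)nonadec-4-en-1-yn-3-ol
Conditions: (R,R)-ProPhenol (10 mol%), Me2Zn (3 equiv), Ph3PO (20 mol%), 9 (3 equiv), toluene, 4 °C; aqueous work-up
Reagents that add atoms: none
Why: Zinc–ProPhenol-catalysed enantioselective addition of a terminal alkyne to an alpha-branched enal should set the carbinol centre under catalyst control; this is the only stereocentre in the route made by catalysis.

**Step 6**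
Reactants: 10 (3S,4E)-4-(dimethoxymethyl)-1-(trimethylsilyl)nonadec-4-en-1-yn-3-ol
Product: 11 tert-butyl{[(3S,4E)-4-(dimethoxymethyl)-1-(trimethylsilyl)nonadec-4-en-1-yn-3-yl]oxy}dimethylsilane
Conditions: TBSCl (1.5 equiv), imidazole (3 equiv), DMF, rt
Reagents that add atoms: tert-butyldimethylsilyl chloride, CC(C)(C)[Si](C)(C)Cl
Why: Standard silylation of a secondary alcohol under non-Lewis-acidic conditions that leave the acetal intact; the bulky silyl ether later differentiates this oxygen from the side-chain hydroxyl and shields one face of the alkylidene.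

**Step 7**
Reactants: 11 (silyl ether with C-silyl alkyne)
Product: 12 tert-butyl{[(3R,4E)-4-(dimethoxymethyl)nonadec-4-en-1-yn-3-yl]oxy}dimethylsilane
Conditions: K2CO3 (0.2 equiv), MeOH, rt
Reagents that add atoms: none
Why: Methanolysis cleaves the C(sp)–SiMe3 bond selectively while the TBS ether and the acetal are stable to carbonate in methanol; the descriptor changes from S to R by priority only.

**Step 8**
Reactants: 12 (terminal alkyne acetal)
Product: 13 (2E,3R)-3-[(tert-butyldimethylsilyl)oxy]-2-pentadecylidenepent-4-ynal
Conditions: PPTS (10 mol%), acetone/H2O (10:1), rt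
Reagents that add atoms: water, O
Why: An allylic dimethyl acetal hydrolyses under mild acid far faster than a secondary TBS ether is cleaved, and the enal is released in its thermodynamically preferred E geometry (alkyl trans to CHO).

**Step 9**
Reactants: 13 (2E,3R)-3-[(tert-butyldimethylsilyl)oxy]-2-pentadecylidenepent-4-ynal
Product: 14 (4R,5E)-4-[(tert-butyldimethylsilyl)oxy]-5-pentadecylidenecyclopent-2-en-1-one
Conditions: [Rh(dppe)]2(BF4)2 (5 mol%; dppe = Ph2PCH2CH2PPh2), degassed acetone, rt to 40 °C
Reagents that add atoms: none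
Why: Oxidative addition of the formyl C–H bond to the cationic monovalent rhodium centre gives an acyl rhodium hydride (trivalent rhodium) that binds the pendant alkyne; net trans hydrometalation puts H on the internal alkyne carbon and rhodium on the terminal carbon cis to the tether, and C–C reductive elimination from the resulting six-membered acyl(alkenyl)rhodacycle forms the C1(=O)–C2 bond and releases the catalyst. The closest known reaction type is the rhodium–diphosphine-catalysed isomerization of 4-alkynals, including 3-alkoxy-4-alkynals, to cyclopent-2-enones by intramolecular trans hydroacylation. The five-membered ring is closed in the endo mode with respect to the alkyne (formally 5-endo-dig, both alkyne carbons end up in the ring), which the trans delivery of acyl and H makes possible and which gives the cis ring alkene directly at the enone oxidation level. No new stereocentre is formed: the silyloxy carbon is not epimerizable because the neighbouring C2 of 13 carries no hydrogen, and the E alkylidene, already the thermodynamic enal geometry, should be carried over unchanged. The step needs endo closure to the cyclopentenone in preference to exo closure to an alkylidenecyclobutanone, to decarbonylation and to reaction at the terminal alkyne C–H; the chelating dppe ligand, the conjugated acyl group (slow to lose CO) and the geminal substitution at C2, which holds CHO and alkyne close, are what should secure it.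

**Step 10**
Reactants: 14 (4R,5E)-4-[(tert-butyldimethylsilyl)oxy]-5-pentadecylidenecyclopent-2-en-1-one
Product: 15 (4R,5S)-4-[(tert-butyldimethylsilyl)oxy]-5-hydroxy-5-[(1S)-1-hydroxypentadecyl]cyclopent-2-en-1-one
Conditions: OsO4 (3 mol%), NMO (1.1 equiv), acetone/H2O (8:1), 0 °C
Reagents that add atoms: N-methylmorpholine N-oxide, C[N+]1([O-])CCOCC1; water, O
Why: Catalytic osmylation should take the exocyclic trisubstituted alkene (more substituted and alkyl-donated) rather than the ring alkene (deactivated by the carbonyl and the allylic silyloxy group), from the face anti to the C4 silyloxy group, so that syn addition to the E alkene sets the C5 hydroxyl trans to the C4 oxygen and the 1'S carbinol in one event.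

**Step 11**
Reactants: 15 (diol)
Product: 16 (1S)-1-[(1S,5R)-5-[(tert-butyldimethylsilyl)oxy]-1-hydroxy-2-oxocyclopent-3-en-1-yl]pentadecyl acetate
Conditions: Ac2O (1.5 equiv), pyridine, DMAP (5 mol%), CH2Cl2, 0 °C
Reagents that add atoms: acetic anhydride, CC(=O)OC(C)=O
Why: Acylation should take the secondary side-chain hydroxyl and leave the tertiary alpha-ketol hydroxyl, while the ring oxygen is still silylated; C5 has no hydrogen, so base-induced loss of the C4 oxygen or of acetate is not possible.

**Step 12**
Reactants: 16 (silyl ether acetate)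
Product: 17 (1S)-1-[(1R,5R)-1,5-dihydroxy-2-oxocyclopent-3-en-1-yl]pentadecyl acetate (target)
Conditions: HF·pyridine, THF, 0 °C to rt
Reagents that add atoms: none
Why: Acidic fluoride cleaves the secondary TBS ether without touching the acetate, the enone or the tertiary alcohol, and the acidic medium disfavours acyl migration.

**Compound list**
1 | 1-hexadecene | CCCCCCCCCCCCCCC=C | starting material
2 | (E)-but-2-enal (crotonaldehyde) | C/C=C/C=O | starting material
3 | (E)-heptadec-2-enal | CCCCCCCCCCCCCC/C=C/C=O | intermediate
4 | rac-(2S,3R)-2,3-dibromoheptadecanal (anti adduct, one enantiomer drawn; not isolated) | CCCCCCCCCCCCCC[C@@H](Br)[C@@H](Br)C=O | intermediate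
5 | (Z)-2-bromoheptadec-2-enal | CCCCCCCCCCCCCC/C=C(\Br)C=O | intermediate
6 | (Z)-2-bromo-1,1-dimethoxyheptadec-2-ene | CCCCCCCCCCCCCC/C=C(\Br)C(OC)OC | intermediate
7 | [(E)-1-(dimethoxymethyl)hexadec-1-en-1-yl]lithium (not isolated) | CCCCCCCCCCCCCC/C=C(\[Li])C(OC)OC | intermediate
8 | (E)-2-(dimethoxymethyl)heptadec-2-enal | CCCCCCCCCCCCCC/C=C(\C=O)C(OC)OC | intermediate
9 | ethynyltrimethylsilane | C#C[Si](C)(C)C | starting material
10 | (3S,4E)-4-(dimethoxymethyl)-1-(trimethylsilyl)nonadec-4-en-1-yn-3-ol | CCCCCCCCCCCCCC/C=C(/C(OC)OC)[C@H](O)C#C[Si](C)(C)C | intermediate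
11 | tert-butyl{[(3S,4E)-4-(dimethoxymethyl)-1-(trimethylsilyl)nonadec-4-en-1-yn-3-yl]oxy}dimethylsilane | CCCCCCCCCCCCCC/C=C(/C(OC)OC)[C@H](O[Si](C)(C)C(C)(C)C)C#C[Si](C)(C)C | intermediate
12 | tert-butyl{[(3R,4E)-4-(dimethoxymethyl)nonadec-4-en-1-yn-3-yl]oxy}dimethylsilane | CCCCCCCCCCCCCC/C=C(/C(OC)OC)[C@H](O[Si](C)(C)C(C)(C)C)C#C | intermediate
13 | (2E,3R)-3-[(tert-butyldimethylsilyl)oxy]-2-pentadecylidenepent-4-ynal | CCCCCCCCCCCCCC/C=C(/C=O)[C@H](O[Si](C)(C)C(C)(C)C)C#C | intermediate
14 | (4R,5E)-4-[(tert-butyldimethylsilyl)oxy]-5-pentadecylidenecyclopent-2-en-1-one | CCCCCCCCCCCCCC/C=C1\[C@H](O[Si](C)(C)C(C)(C)C)C=CC1=O | intermediate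
15 | (4R,5S)-4-[(tert-butyldimethylsilyl)oxy]-5-hydroxy-5-[(1S)-1-hydroxypentadecyl]cyclopent-2-en-1-one | CCCCCCCCCCCCCC[C@H](O)[C@@]1(O)C(=O)C=C[C@H]1O[Si](C)(C)C(C)(C)C | intermediate
16 | (1S)-1-[(1S,5R)-5-[(tert-butyldimethylsilyl)oxy]-1-hydroxy-2-oxocyclopent-3-en-1-yl]pentadecyl acetate | CCCCCCCCCCCCCC[C@H](OC(C)=O)[C@@]1(O)C(=O)C=C[C@H]1O[Si](C)(C)C(C)(C)C | intermediate
17 | (1S)-1-[(1R,5R)-1,5-dihydroxy-2-oxocyclopent-3-en-1-yl]pentadecyl acetate | CCCCCCCCCCCCCC[C@H](OC(C)=O)[C@@]1(O)C(=O)C=C[C@H]1O | target

**Step count and risks**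
Total step count: 12. Longest linear sequence: 12 steps (from 1-hexadecene).

The three steps most likely to fail:

Step 9 (ring closure). The terminal alkyne may divert the cationic rhodium catalyst (alkynyl or vinylidene formation, oligomerization), or the conjugated acyl rhodium hydride may decarbonylate or close in the exo mode faster than it eliminates to the five-membered ring. The fallback forms the same bond by a Nozaki–Hiyama–Kishi closure at the alcohol oxidation level and sets out from 12. Iodination of the terminal alkyne (N-iodosuccinimide, AgNO3 cat., acetone) gives the iodoalkyne F1. Cis-selective diimide reduction (2-nitrobenzenesulfonylhydrazide, Et3N) gives the (Z)-alkenyl iodide F2. Acetal hydrolysis (PPTS, acetone/H2O) gives the iodo enal F3. Intramolecular coupling with CrCl2 and catalytic NiCl2 in DMF closes the ring to the dienol F4, whose carbinol epimers are of no consequence, and MnO2 oxidation returns to the route at 14.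

Step 10 (dihydroxylation). Osmylation may also attack the ring enone alkene or over-oxidize, and facial discrimination on the ring may be incomplete. The fallback inverts the order of events and sets out from 12, where the trisubstituted alkene is the only one present and allylic 1,3-strain holds the silyloxy centre so that the reagent enters anti to it. OsO4/NMO gives the diol F5, Ac2O/pyridine/DMAP gives the acetate F6, and LiBF4 in wet MeCN unmasks the hydroxy aldehyde F7. The same [Rh(dppe)]2(BF4)2 hydroacylation then closes the ring on the saturated 4-alkynal and comes back to the route at 16.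

Step 5 (alkynylation). Enantioselectivity may erode with the crowded alpha-branched enal, and the enal may lose its alkene geometry by reversible conjugate addition under the zinc alkoxide conditions. The fallback avoids the free enal and sets out from 6. Bromine–lithium exchange (t-BuLi, Et2O, −78 °C) and addition to 3-(trimethylsilyl)propynal give the racemic alcohol F8. MnO2 oxidation gives the ynone F9, and reagent-controlled reduction (Alpine-Borane, or a Corey–Bakshi–Shibata reduction, antipode chosen for the S carbinol) comes back to the route at 10.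

**Further compounds**
F1 | step 9 | tert-butyl{[(3S,4E)-4-(dimethoxymethyl)-1-iodononadec-4-en-1-yn-3-yl]oxy}dimethylsilane | CCCCCCCCCCCCCC/C=C(/C(OC)OC)[C@H](O[Si](C)(C)C(C)(C)C)C#CI
F2 | step 9 | tert-butyl{[(1Z,3R,4E)-4-(dimethoxymethyl)-1-iodononadeca-1,4-dien-3-yl]oxy}dimethylsilane | CCCCCCCCCCCCCC/C=C(/C(OC)OC)[C@H](O[Si](C)(C)C(C)(C)C)/C=C\I
F3 | step 9 | (2E,3R,4Z)-3-[(tert-butyldimethylsilyl)oxy]-5-iodo-2-pentadecylidenepent-4-enal | CCCCCCCCCCCCCC/C=C(/C=O)[C@H](O[Si](C)(C)C(C)(C)C)/C=C\I
F4 | step 9 | (4R,5Z)-4-[(tert-butyldimethylsilyl)oxy]-5-pentadecylidenecyclopent-2-en-1-ol (both C1 epimers) | CCCCCCCCCCCCCC/C=C1\[C@H](O[Si](C)(C)C(C)(C)C)C=CC1O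
F5 | step 10 | (3R,4S,5S)-3-[(tert-butyldimethylsilyl)oxy]-4-(dimethoxymethyl)nonadec-1-yne-4,5-diol | CCCCCCCCCCCCCC[C@H](O)[C@@]([C@H](O[Si](C)(C)C(C)(C)C)C#C)(O)C(OC)OC
F6 | step 10 | (3R,4S,5S)-3-[(tert-butyldimethylsilyl)oxy]-4-(dimethoxymethyl)-4-hydroxynonadec-1-yn-5-yl acetate | CCCCCCCCCCCCCC[C@H](OC(C)=O)[C@@]([C@H](O[Si](C)(C)C(C)(C)C)C#C)(O)C(OC)OC
F7 | step 10 | (3R,4S,5S)-3-[(tert-butyldimethylsilyl)oxy]-4-formyl-4-hydroxynonadec-1-yn-5-yl acetate | CCCCCCCCCCCCCC[C@H](OC(C)=O)[C@@]([C@H](O[Si](C)(C)C(C)(C)C)C#C)(O)C=O
F8 | step 5 | rac-(E)-4-(dimethoxymethyl)-1-(trimethylsilyl)nonadec-4-en-1-yn-3-ol | CCCCCCCCCCCCCC/C=C(/C(OC)OC)C(O)C#C[Si](C)(C)C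
F9 | step 5 | (Z)-4-(dimethoxymethyl)-1-(trimethylsilyl)nonadec-4-en-1-yn-3-one | CCCCCCCCCCCCCC/C=C(/C(OC)OC)C(=O)C#C[Si](C)(C)C
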